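Ring A is grown onto a finished B–C unit instead of being bought. Removing C5–C8 leaves a kojic-acid-derived 2-aryl-3-methoxypyran-4-one (ring C, O3 already in place) that bears a diazoacetyl group at C8a and an unsubstituted C4a–H. The other partner is a two-carbon siloxyacetylene. One operation, a photo-Wolff/ketene–alkyne [2+2]/4π-opening/6π-closure cascade, makes C8a–C8, C7–C8, C5–C6 and C4a–C5 and aromatises ring A. It exploits the meta relation of O5 and O7 on ring A, which mirrors the polarity of a ketene carbonyl (C5) and an ynol ether carbon (C7). It also uses the C8a=C4a bond of ring C as the built-in vinyl unit. The 5-OH emerges free and O7 silylated.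

Key step: step 12

Remark: the target has no stereocentre and its only acyclic alkene carries two identical methyl groups, so it is achiral and there is no enantiomer to select; flavone numbering (O1, C2–C4, C4a, C5–C8, C8a, primes for ring B) is used for the late compounds.

Step 1
Reactants: 1 4-bromo-2-methoxyphenol; 2 3-chloro-3-methylbut-1-yne
Product: 3 4-bromo-2-methoxy-1-[(2-methylbut-3-yn-2-yl)oxy]benzene
Conditions: CuCl2·2H2O (1 mol%), DBU, MeCN, 0 °C to rt
Reagents that add atoms: none
Why: Copper-catalysed O-propargylation of a phenol by a tertiary propargylic chloride is the standard entry to aryl 1,1-dimethylpropargyl ethers and leaves the aryl bromide untouched.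

Step 2
Reactants: 3 4-bromo-2-methoxy-1-[(2-methylbut-3-yn-2-yl)oxy]benzene
Product: 4 4-bromo-2-methoxy-1-[(2-methylbut-3-en-2-yl)oxy]benzene
Conditions: H2 (1 atm), Lindlar catalyst, quinoline, EtOAc, rt
Reagents that add atoms: none
Why: Lindlar semihydrogenation stops at the terminal alkene and, at room temperature on a poisoned catalyst, should neither cleave the C–Br bond nor trigger chromene formation.

Step 3
Reactants: 4 4-bromo-2-methoxy-1-[(2-methylbut-3-en-2-yl)oxy]benzene
Product: 6 4-bromo-2-methoxy-6-(3-methylbut-2-enyl)phenol, via ortho-dienone 5 (not isolated)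
Conditions: xylenes (degassed), 140 °C, sealed vessel
Reagents that add atoms: none
Why: The aromatic Claisen rearrangement ([3,3]-sigmatropic shift) inverts the reverse-prenyl ether into a normal prenyl group at C6, the only free ortho position, and the sp3 centre of 5 is erased on tautomerisation to the phenol.

Step 4
Reactants: 6 4-bromo-2-methoxy-6-(3-methylbut-2-enyl)phenol
Product: 7 [4-bromo-2-methoxy-6-(3-methylbut-2-enyl)phenoxy]triisopropylsilane
Conditions: TIPSOTf, 2,6-lutidine, CH2Cl2, 0 °C to rt
Reagents that add atoms: triisopropylsilyl trifluoromethanesulfonate, CC(C)[Si](C(C)C)(C(C)C)OS(=O)(=O)C(F)(F)F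
Why: O-silylation with the silyl triflate and a hindered pyridine base overcomes the double ortho substitution of the phenol, and the buffered medium protects the ortho-prenylphenol from acid-induced chroman formation.

Step 5
Reactants: 7 [4-bromo-2-methoxy-6-(3-methylbut-2-enyl)phenoxy]triisopropylsilane
Product: 8 2-[3-methoxy-5-(3-methylbut-2-enyl)-4-(triisopropylsilyloxy)phenyl]-4,4,5,5-tetramethyl-1,3,2-dioxaborolane
Conditions: B2pin2, PdCl2(dppf) (3 mol%), KOAc, 1,4-dioxane, 85 °C
Reagents that add atoms: bis(pinacolato)diboron, CC1(C)OB(OC1(C)C)B1OC(C)(C)C(C)(C)O1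
Why: Miyaura borylation tolerates the silyl ether, the methyl ether and the trisubstituted alkene, and the weak acetate base suppresses biaryl homocoupling.

Step 6
Reactants: 9 kojic acid
Product: 10 5-hydroxy-2-(hydroxymethyl)-6-iodopyran-4-one
Conditions: NIS, DMF, 0 °C to rt, dark
Reagents that add atoms: N-iodosuccinimide, O=C1CCC(=O)N1I
Why: Electrophilic iodination of the enolic 3-hydroxy-4-pyranone unit goes to C6, the carbon next to the 5-OH at which kojic acid undergoes its electrophilic substitutions (halogenation, Mannich reaction, hydroxymethylation).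

Step 7
Reactants: 10 5-hydroxy-2-(hydroxymethyl)-6-iodopyran-4-one
Product: 11 2-(hydroxymethyl)-6-iodo-5-methoxypyran-4-one
Conditions: MeI, K2CO3, DMF, rt
Reagents that add atoms: iodomethane, CI
Why: The Williamson etherification is selective because carbonate deprotonates only the acidic enolic OH while the primary alcohol stays neutral.

Step 8
Reactants: 11 2-(hydroxymethyl)-6-iodo-5-methoxypyran-4-one
Product: 13 6-iodo-5-methoxy-4-oxo-4H-pyran-2-carboxylic acid, via aldehyde 12 (not isolated)
Conditions: CrO3, H2SO4, H2O, acetone, 0 °C to rt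
Reagents that add atoms: water, O
Why: Jones oxidation of 5-O-alkyl kojic acids to the corresponding pyranone-2-carboxylic acids is well established, and it is placed here because no prenyl group or silyl ether is yet present.

Step 9
Reactants: 13 6-iodo-5-methoxy-4-oxo-4H-pyran-2-carboxylic acid; 8 2-[3-methoxy-5-(3-methylbut-2-enyl)-4-(triisopropylsilyloxy)phenyl]-4,4,5,5-tetramethyl-1,3,2-dioxaborolane
Product: 14 5-methoxy-6-[3-methoxy-5-(3-methylbut-2-enyl)-4-(triisopropylsilyloxy)phenyl]-4-oxo-4H-pyran-2-carboxylic acid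
Conditions: PdCl2(dppf) (5 mol%), K3PO4, 1,4-dioxane/H2O, 65 °C; mildly acidic work-up
Reagents that add atoms: none
Why: In this Suzuki–Miyaura coupling the C–I bond of the vinylogous acyl iodide adds Pd(0) readily, and the carboxylate formed in situ lowers the electrophilicity of the pyranone toward aqueous base without disturbing transmetalation.

Step 10
Reactants: 14 5-methoxy-6-[3-methoxy-5-(3-methylbut-2-enyl)-4-(triisopropylsilyloxy)phenyl]-4-oxo-4H-pyran-2-carboxylic acid; 15 trimethylsilyldiazomethane
Product: 17 6-(diazoacetyl)-3-methoxy-2-[3-methoxy-5-(3-methylbut-2-enyl)-4-(triisopropylsilyloxy)phenyl]pyran-4-one, via mixed anhydride 16 (not isolated)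
Conditions: i-BuOCOCl, N-methylmorpholine, THF, −15 °C; then 15, THF/MeCN, 0 °C to rt; aq. NaHCO3
Reagents that add atoms: isobutyl chloroformate, CC(C)COC(=O)Cl (its atoms stay only in 16)
Why: C-acylation of a diazoalkane by a mixed carbonic anhydride (first stage of the Arndt–Eistert sequence, silyldiazomethane variant) avoids HCl, which would add to the prenyl alkene, and the silyl group is lost to the carbonate leaving group and on work-up.

Step 11
Reactants: 18 3-phenylisoxazole
Product: 20 (triisopropylsilyloxy)acetylene, via lithium ethynolate 19 (not isolated)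
Conditions: LDA, THF, −78 °C; then TIPSOTf, −78 to 0 °C; hexane, cold aq. NaHCO3, short Et3N-deactivated silica plug
Reagents that add atoms: triisopropylsilyl trifluoromethanesulfonate, CC(C)[Si](C(C)C)(C(C)C)OS(=O)(=O)C(F)(F)F; lithium diisopropylamide, [Li+].CC(C)[N-]C(C)C (lithium held only in 19)
Why: Deprotonation of a 3-substituted isoxazole at C5 triggers the known base-induced cycloreversion into a nitrile and a lithium ynolate without excess base, and ynolate O-silylation is favoured by the hard, bulky silyl triflate.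

Step 12
Reactants: 17 6-(diazoacetyl)-3-methoxy-2-[3-methoxy-5-(3-methylbut-2-enyl)-4-(triisopropylsilyloxy)phenyl]pyran-4-one; 20 (triisopropylsilyloxy)acetylene
Product: 25 7,4'-bis-O-triisopropylsilyl dodoviscin J, via pyranonylketene 21 (not isolated), via siloxycyclobutenone 22 (not isolated), via dienylketene 23 (not isolated), via C4a-H dienone 24 (not isolated)
Conditions: 20 (3 equiv), degassed ClCH2CH2Cl (0.02 M), 450 nm LED, 20 °C; then 80 °C, dark
Reagents that add atoms: none
Why: Proposed new method: irradiation at 450 nm should excite only the weak n–π* band of the diazoketone, well to the red of the 2-aryl-3-methoxypyranone and flavone chromophores whose UV photochemistry is thereby avoided, and N2 loss with 1,2-shift of the pyranonyl carbon (Wolff rearrangement, C8a–C8) gives ketene 21, conjugated with the C8a=C4a bond of ring C. The electron-rich CH terminus of 20 attacks the ketene carbonyl carbon (C5–C6) and the oxygen-bearing carbon closes onto C8 (C7–C8) in a [2+2] cycloaddition, so the polarisation of the ynol ether alone fixes the regiochemistry and places O7 meta to O5 in cyclobutenone 22. At 80 °C reversible conrotatory 4π opening gives dienylketene 23, and the isomer that holds the ketene arm cis to the pyranone is drained by disrotatory 6π electrocyclisation, which closes six-membered ring A (C4a–C5) onto C4a, the only open terminus and the nucleophilic β-carbon of the O1–C8a=C4a enol ether, matched to the electrophilic ketene carbon. Dienone 24 holds its C4a–H between two carbonyl groups and should enolise at once to the chelated 5-OH of 25, so the transient sp3 centres of 22 and 24 vanish and no stereocontrol is required. The closest known reaction type is the diazoketone (photo-Wolff) variant of the Danheiser benzannulation of aryl and five-membered heteroaryl diazoketones with siloxyalkynes; the 4-pyranon-2-yl migrating group and the visible-light trigger are the untested elements. Chemoselectivity over the prenyl alkene is secured by the far greater ketenophilicity of the ynol ether used in excess, by high dilution and by the absence of metal catalysts that would favour carbenoid cyclopropanation or activate the siloxyalkyne.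

Step 13
Reactants: 25 7,4'-bis-O-triisopropylsilyl dodoviscin J
Product: 26 dodoviscin J
Conditions: TBAF, AcOH, THF, 0 °C
Reagents that add atoms: none
Why: Fluoride-mediated desilylation of aryl silyl ethers is fast at 0 °C, and the acetic acid buffer keeps the medium neither basic enough to degrade the polyphenol nor acidic enough to cyclise the ortho-prenylphenol to a chroman.

Compound list
1 | 4-bromo-2-methoxyphenol | COc1cc(Br)ccc1O | starting material
2 | 3-chloro-3-methylbut-1-yne | C#CC(C)(C)Cl | starting material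
3 | 4-bromo-2-methoxy-1-[(2-methylbut-3-yn-2-yl)oxy]benzene | COc1cc(Br)ccc1OC(C)(C)C#C | intermediate
4 | 4-bromo-2-methoxy-1-[(2-methylbut-3-en-2-yl)oxy]benzene | COc1cc(Br)ccc1OC(C)(C)C=C | intermediate
5 | 4-bromo-2-methoxy-6-(3-methylbut-2-enyl)cyclohexa-2,4-dien-1-one (racemic, transient) | COC1=CC(Br)=CC(CC=C(C)C)C1=O | intermediate (not isolated)
6 | 4-bromo-2-methoxy-6-(3-methylbut-2-enyl)phenol | COc1cc(Br)cc(CC=C(C)C)c1O | intermediate
7 | [4-bromo-2-methoxy-6-(3-methylbut-2-enyl)phenoxy]triisopropylsilane | COc1cc(Br)cc(CC=C(C)C)c1O[Si](C(C)C)(C(C)C)C(C)C | intermediate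
8 | 2-[3-methoxy-5-(3-methylbut-2-enyl)-4-(triisopropylsilyloxy)phenyl]-4,4,5,5-tetramethyl-1,3,2-dioxaborolane | COc1cc(B2OC(C)(C)C(C)(C)O2)cc(CC=C(C)C)c1O[Si](C(C)C)(C(C)C)C(C)C | intermediate
9 | kojic acid, 5-hydroxy-2-(hydroxymethyl)pyran-4-one | OCc1cc(=O)c(O)co1 | starting material
10 | 5-hydroxy-2-(hydroxymethyl)-6-iodopyran-4-one | OCc1cc(=O)c(O)c(I)o1 | intermediate
11 | 2-(hydroxymethyl)-6-iodo-5-methoxypyran-4-one | OCc1cc(=O)c(OC)c(I)o1 | intermediate
12 | 6-iodo-5-methoxy-4-oxo-4H-pyran-2-carbaldehyde | O=Cc1cc(=O)c(OC)c(I)o1 | intermediate (not isolated)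
13 | 6-iodo-5-methoxy-4-oxo-4H-pyran-2-carboxylic acid | OC(=O)c1cc(=O)c(OC)c(I)o1 | intermediate
14 | 5-methoxy-6-[3-methoxy-5-(3-methylbut-2-enyl)-4-(triisopropylsilyloxy)phenyl]-4-oxo-4H-pyran-2-carboxylic acid | OC(=O)c1cc(=O)c(OC)c(-c2cc(OC)c(O[Si](C(C)C)(C(C)C)C(C)C)c(CC=C(C)C)c2)o1 | intermediate
15 | trimethylsilyldiazomethane | C[Si](C)(C)C=[N+]=[N-] | starting material
16 | isobutyl carbonic anhydride of acid 14 | CC(C)COC(=O)OC(=O)c1cc(=O)c(OC)c(-c2cc(OC)c(O[Si](C(C)C)(C(C)C)C(C)C)c(CC=C(C)C)c2)o1 | intermediate (not isolated)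
17 | 6-(diazoacetyl)-3-methoxy-2-[3-methoxy-5-(3-methylbut-2-enyl)-4-(triisopropylsilyloxy)phenyl]pyran-4-one | [N-]=[N+]=CC(=O)c1cc(=O)c(OC)c(-c2cc(OC)c(O[Si](C(C)C)(C(C)C)C(C)C)c(CC=C(C)C)c2)o1 | intermediate
18 | 3-phenylisoxazole | c1ccc(cc1)-c1ccon1 | starting material
19 | lithium ethynolate | [Li+].[O-]C#C | intermediate (not isolated)
20 | (triisopropylsilyloxy)acetylene | C#CO[Si](C(C)C)(C(C)C)C(C)C | intermediate
21 | ketene of Wolff rearrangement, 6-(2-oxoethenyl)-3-methoxy-2-arylpyran-4-one | O=C=Cc1cc(=O)c(OC)c(-c2cc(OC)c(O[Si](C(C)C)(C(C)C)C(C)C)c(CC=C(C)C)c2)o1 | intermediate (not isolated)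
22 | 4-(pyranon-2-yl)-3-(triisopropylsilyloxy)cyclobut-2-en-1-one (racemic, transient) | O=C1C=C(O[Si](C(C)C)(C(C)C)C(C)C)C1c1cc(=O)c(OC)c(-c2cc(OC)c(O[Si](C(C)C)(C(C)C)C(C)C)c(CC=C(C)C)c2)o1 | intermediate (not isolated)
23 | dienylketene, reactive isomer with the ketene arm cis to the pyranone | O=C=C/C(O[Si](C(C)C)(C(C)C)C(C)C)=C\c1cc(=O)c(OC)c(-c2cc(OC)c(O[Si](C(C)C)(C(C)C)C(C)C)c(CC=C(C)C)c2)o1 | intermediate (not isolated)
24 | C4a-H keto tautomer of 25 (racemic, transient) | COC1=C(c2cc(OC)c(O[Si](C(C)C)(C(C)C)C(C)C)c(CC=C(C)C)c2)OC2=CC(O[Si](C(C)C)(C(C)C)C(C)C)=CC(=O)C2C1=O | intermediate (not isolated)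
25 | 7,4'-bis-O-triisopropylsilyl dodoviscin J | COc1cc(-c2oc3cc(O[Si](C(C)C)(C(C)C)C(C)C)cc(O)c3c(=O)c2OC)cc(CC=C(C)C)c1O[Si](C(C)C)(C(C)C)C(C)C | intermediate
26 | dodoviscin J, 5,7-dihydroxy-2-[4-hydroxy-3-methoxy-5-(3-methylbut-2-enyl)phenyl]-3-methoxychromen-4-one (achiral) | COc1cc(-c2oc3cc(O)cc(O)c3c(=O)c2OC)cc(CC=C(C)C)c1O | target

Total step count: 13.
Longest linear sequence: 9 (steps 1, 2, 3, 4, 5, 9, 10, 12, 13).

Steps most likely to fail

1. Step 12 (bears the label Proposed new method).
- What may go wrong: The pyranone may divert into valence isomerisation under light or heat. The ketene may dimerise or be intercepted before the alkyne reaches it. The cascade may also stall at the cyclobutenone stage, because 6π closure has to break the cross-conjugation of ring C.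
- Fallback (known chemistry; ring A bought, ring C made): it sets out from bromide 7 and comes back at target 26. Bromine–lithium exchange (n-BuLi, THF, −78 °C) and carboxylation with CO2 should give 3-methoxy-5-(3-methylbut-2-enyl)-4-(triisopropylsilyloxy)benzoic acid F1. 1-Chloro-N,N,2-trimethylprop-1-en-1-amine (CH2Cl2, 0 °C) then converts it under neutral conditions into 3-methoxy-5-(3-methylbut-2-enyl)-4-(triisopropylsilyloxy)benzoyl chloride F2. Commercial 2-methoxy-1-(2,4,6-trihydroxyphenyl)ethanone is turned into its polylithium salt with excess LiHMDS (THF, −78 °C). It is C-aroylated with F2 (Baker–Venkataraman-type diketone synthesis) to give 2-methoxy-1-[3-methoxy-5-(3-methylbut-2-enyl)-4-(triisopropylsilyloxy)phenyl]-3-(2,4,6-trihydroxyphenyl)propane-1,3-dione F3. Cyclodehydration (NaOAc, AcOH, 90 °C) closes ring C to 4'-O-triisopropylsilyl dodoviscin J F4, and the conditions of step 13 release 26.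

2. Step 11.
- What may go wrong: The sterically unprotected carbon terminus of ynolate 19 may be silylated in competition with oxygen. The terminal siloxyalkyne may also suffer O-to-C silyl shift, hydrolysis or evaporative loss during isolation.
- Fallback (carbon terminus blocked, different ynolate source): it sets out from diazoketone 17 and comes back at target 26. Commercial ethynyltrimethylsilane is lithiated (n-BuLi, THF, −78 °C) and oxidised with lithium tert-butyl peroxide (t-BuOOH, LiHMDS, −78 to 0 °C) to lithium (trimethylsilyl)ethynolate F5. Its hindered carbon leaves only oxygen open to TIPSOTf, which should give the less volatile triisopropyl{[(trimethylsilyl)ethynyl]oxy}silane F6. Under the conditions of step 12, 17 and F6 should give 6-trimethylsilyl-7,4'-bis-O-triisopropylsilyl dodoviscin J F7, the silicon-bearing alkyne carbon becoming C6. The conditions of step 13 then remove both O-silyl groups. They also remove the C-silyl group by ipso-protodesilylation at the doubly oxygen-flanked C6, to give 26.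

3. Step 10.
- What may go wrong: The weakly nucleophilic silyldiazomethane may attack the carbonate carbonyl of 16 and return an ester. It may also add as a 1,3-dipole across the doubly activated C4a=C8a bond.
- Fallback (diazo group by transfer onto a methyl ketone instead of acylation of a diazoalkane): it sets out from acid 14 and comes back at diazoketone 17. Amide coupling (MeNHOMe·HCl, EDCI, N-methylmorpholine, CH2Cl2) should give the Weinreb amide N,5-dimethoxy-N-methyl-6-[3-methoxy-5-(3-methylbut-2-enyl)-4-(triisopropylsilyloxy)phenyl]-4-oxo-4H-pyran-2-carboxamide F8. MeMgBr (THF, −78 °C) should then give 6-acetyl-3-methoxy-2-[3-methoxy-5-(3-methylbut-2-enyl)-4-(triisopropylsilyloxy)phenyl]pyran-4-one F9. Kinetic enolisation and trifluoroacetylation (LiHMDS, THF, −78 °C; CF3CO2CH2CF3) give the 4,4,4-trifluoro-1-(pyranon-2-yl)butane-1,3-dione F10. This is treated crude with MsN3, Et3N and H2O in MeCN (detrifluoroacetylative diazo transfer) to give 17.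

Further compounds
F1 | step 12 | 3-methoxy-5-(3-methylbut-2-enyl)-4-(triisopropylsilyloxy)benzoic acid | COc1cc(C(=O)O)cc(CC=C(C)C)c1O[Si](C(C)C)(C(C)C)C(C)C
F2 | step 12 | 3-methoxy-5-(3-methylbut-2-enyl)-4-(triisopropylsilyloxy)benzoyl chloride | COc1cc(C(=O)Cl)cc(CC=C(C)C)c1O[Si](C(C)C)(C(C)C)C(C)C
F3 | step 12 | 2-methoxy-1-[3-methoxy-5-(3-methylbut-2-enyl)-4-(triisopropylsilyloxy)phenyl]-3-(2,4,6-trihydroxyphenyl)propane-1,3-dione (racemic, enolisable) | COC(C(=O)c1c(O)cc(O)cc1O)C(=O)c1cc(OC)c(O[Si](C(C)C)(C(C)C)C(C)C)c(CC=C(C)C)c1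
F4 | step 12 | 4'-O-triisopropylsilyl dodoviscin J | COc1cc(-c2oc3cc(O)cc(O)c3c(=O)c2OC)cc(CC=C(C)C)c1O[Si](C(C)C)(C(C)C)C(C)C
F5 | step 11 | lithium (trimethylsilyl)ethynolate | [Li+].[O-]C#C[Si](C)(C)C
F6 | step 11 | triisopropyl{[(trimethylsilyl)ethynyl]oxy}silane | C[Si](C)(C)C#CO[Si](C(C)C)(C(C)C)C(C)C
F7 | step 11 | 6-trimethylsilyl-7,4'-bis-O-triisopropylsilyl dodoviscin J | COc1cc(-c2oc3cc(O[Si](C(C)C)(C(C)C)C(C)C)c([Si](C)(C)C)c(O)c3c(=O)c2OC)cc(CC=C(C)C)c1O[Si](C(C)C)(C(C)C)C(C)C
F8 | step 10 | N,5-dimethoxy-N-methyl-6-[3-methoxy-5-(3-methylbut-2-enyl)-4-(triisopropylsilyloxy)phenyl]-4-oxo-4H-pyran-2-carboxamide | CON(C)C(=O)c1cc(=O)c(OC)c(-c2cc(OC)c(O[Si](C(C)C)(C(C)C)C(C)C)c(CC=C(C)C)c2)o1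
F9 | step 10 | 6-acetyl-3-methoxy-2-[3-methoxy-5-(3-methylbut-2-enyl)-4-(triisopropylsilyloxy)phenyl]pyran-4-one | CC(=O)c1cc(=O)c(OC)c(-c2cc(OC)c(O[Si](C(C)C)(C(C)C)C(C)C)c(CC=C(C)C)c2)o1
F10 | step 10 | 4,4,4-trifluoro-1-{5-methoxy-6-[3-methoxy-5-(3-methylbut-2-enyl)-4-(triisopropylsilyloxy)phenyl]-4-oxo-4H-pyran-2-yl}butane-1,3-dione | O=C(CC(=O)C(F)(F)F)c1cc(=O)c(OC)c(-c2cc(OC)c(O[Si](C(C)C)(C(C)C)C(C)C)c(CC=C(C)C)c2)o1
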